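The data come from a simulation on assumed constants; scatter was added.

**The number.** A small charge of capture agent, 1.00 mM against 0.050 M of solid substrate, can remove one open intermediate per molecule. Partner opens starting material one to one, so it is the limiting reagent whenever its charge is below the substrate's. Both facts fold into one dimensionless number, the usable fraction u: the lesser of the partner and substrate charges, minus the capture agent charge, over the substrate charge. For theta, u = 0.980.

| setting | winter | midnight | delta | zeta | theta | beta | eta |
|---|---|---|---|---|---|---|---|
| solid substrate | 0.050 M | 0.050 M | 0.050 M | 0.050 M | 0.050 M | 0.050 M | 0.050 M |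
| partner | 0.025 M | 0.15 M | 0.0200 M | 0.0300 M | 0.0500 M | 0.0600 M | 0.100 M |
| capture agent | 1 mM | 1 mM | 1.00 mM | 1.00 mM | 1.00 mM | 1.00 mM | 1.00 mM |
| remark | run made earlier | run made earlier |  |  |  |  |  |
| time |  |  | 3.0 min | 3.0 min | 3.0 min | 3.0 min | 3.0 min |

- winter (time / min: target / %): 0.500: 30.1; 1.00: 34.3; 1.50: 35.0; 2.00: 32.9; 2.50: 31.5; 3.00: 33.9
- midnight (time / min: target / %): 0.200: 43.0; 0.667: 73.7; 1.00: 68.7; 1.50: 70.2; 2.50: 65.5; 3.00: 66.0

(readings scatter by 1 percentage point)

1. amount of target at the end, in percent of the solid substrate charged for delta, zeta, theta, beta, eta, in this order
2. how the row runs (hardly changes / rises, then falls / rises all the way / falls, then rises / falls all the way)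

- given per volume of solution although it is solid: solid substrate
- steps under discussion: open intermediate + capture agent -> trapped intermediate; open intermediate <-> isomer of the product; solid substrate <-> starting material; open intermediate <-> target; starting material + partner -> open intermediate + by-product
- at the start none of the solid substrate is in solution
- a step back or a flat step of under half a point counts as no turn
- "hardly changes" means that all values lie within two and a half points (for a concentration: within two and a half percent of the largest)

**The frozen share.** Midnight has u = 0.980, and its last two readings give a target share s = 0.671 of u. Winter has u = 0.480 and reads 0.681, so one share serves both runs. Delta has u = 0.380, and s, frozen at the midnight reading, gives 25.5% for delta, 38.9% for zeta and 65.8% for theta, beta and eta.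

**The weak point.** Theta charges partner and substrate equally, so u assumes a finished reaction with neither in excess, and neither earlier run has equal charges from which to read a tail.

**The forecast.** It gives 25.7%, 39.2%, 63.5%, 66% and 66.2%, a row that rises all the way. It lies below my theta figure, holding that “the stoichiometric case may leave a slow tail”.

    open intermediate + capture agent → trapped intermediate (k = 3.80 M⁻¹ s⁻¹)
    open intermediate ⇌ isomer of the product (K = 2.30, k = 0.00330 s⁻¹)
    solid substrate ⇌ starting material, rate k3*(cs3 - [starting material]) while solid is left; crystals form when [starting material] > cs3 (solubility = 32.0 mM, k = 0.440 s⁻¹)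
    open intermediate ⇌ target (K = 3.20, k = 0.0980 s⁻¹)
    starting material + partner → open intermediate + by-product (k = 3.60 M⁻¹ s⁻¹)

**The flask.** The row ends at 25.6%, 39.0%, 63.9%, 65.9% and 65.6%, and it rises all the way: eta's step back of 0.3 percentage points from beta lies under the 0.5 point below which a step counts as no turn. Target over u is 0.674 in delta and 0.652 in theta, and theta still holds 3.06% starting material at 3.00 min. In delta, open intermediate and target relax with a half-life of 0.0898 min, shorter than the 2.44 min of open intermediate and isomer of the product, and short against the 3.0 min of the run. The isomer of the product in delta stands at 4.69% after 3.00 min and 13.2% after 30.0 min.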